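**Retrosynthetic overview**
- The target is reached by phenol desilylation, O-acetylation and syn-hydrogenation of a C7'=C8' alkene in an (E)-homoallylic alcohol; the hydrogenation sets C8'.
- That alcohol comes from a one-pot three-component union: the C7'–C8' bond by a 1,2-boronate (metalate) shift of a butenyl group onto the lithiated guaiacyl-methyl carbamate carbon, then the C8–C7 bond by allylboration of veratraldehyde.
- Enabling feature: the benzylic C7' of the guaiacyl ring is flanked by the methyl-bearing C8' and C8, so C7'(B)–C8'(Me)=C8(Me) is an α-aryl (Z)-crotyl boronate whose γ-carbon C8 is one bond from the carbinol carbon C7 of the veratryl ring. The boron-bearing C7' is a temporary stereocentre that relays chirality to C7 and C8 and is then erased.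
- Building blocks: vanillyl alcohol, (Z)-2-bromobut-2-ene and veratraldehyde. No ring is formed; both benzene rings are bought intact.

Key step: step 4

Remark: lignan locants are used in the text (C7' = benzylic carbon on the guaiacyl ring, C8' and C8 = the two methyl-bearing carbons, C7 = the oxygenated benzylic carbon on the veratryl ring). It is assumed that the sense of induction of the chiral ligands in steps 4 and 6 can be set by the choice of ligand enantiomer; the configurations drawn are those required.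

**Step 1**
Reactants: 1 4-(hydroxymethyl)-2-methoxyphenol (vanillyl alcohol)
Product: 3 [3-methoxy-4-(triisopropylsilyloxy)phenyl]methanol, via sodium phenoxide 2 (not isolated)
Conditions: NaH (1.0 equiv), DMF, 0 °C; TIPSCl (1.05 equiv), 0 °C → rt
Reagents that add atoms: chlorotriisopropylsilane (TIPSCl), CC(C)[Si](Cl)(C(C)C)C(C)C
Why: O-silylation of a phenoxide; one equivalent of NaH removes only the phenolic proton (pKa about 10 against about 15 for the benzylic alcohol), and the neutral primary alcohol does not react with the hindered silyl chloride without a nucleophilic catalyst.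

**Step 2**
Reactants: 3 [3-methoxy-4-(triisopropylsilyloxy)phenyl]methanol
Product: 4 [3-methoxy-4-(triisopropylsilyloxy)phenyl]methyl N,N-di(propan-2-yl)carbamate
Conditions: i-Pr2NCOCl (1.2 equiv), Et3N (1.5 equiv), DMAP (cat.), toluene, 90 °C
Reagents that add atoms: N,N-diisopropylcarbamoyl chloride, CC(C)N(C(C)C)C(Cl)=O
Why: Carbamoylation of a primary alcohol with a carbamoyl chloride (formation of a Hoppe carbamate) under amine base, conditions to which the aryl silyl ether is inert.

**Step 3**
Reactants: 5 (Z)-2-bromobut-2-ene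
Product: 7 (E)-2-(but-2-en-2-yl)-4,4,5,5-tetramethyl-1,3,2-dioxaborolane, via alkenyllithium 6 (not isolated)
Conditions: t-BuLi (2.0 equiv), Et2O, −78 °C; i-PrOBpin, −78 °C → rt; H2O
Reagents that add atoms: 2-isopropoxy-4,4,5,5-tetramethyl-1,3,2-dioxaborolane, CC(C)OB1OC(C)(C)C(C)(C)O1
Why: Bromine–lithium exchange of an alkenyl bromide proceeds with retention of the double-bond geometry, and the alkenyllithium is trapped by the isopropoxyboronate (borylation of an organolithium), so boron ends up cis to the C3 methyl group.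

**Step 4**
Reactants: 4 [3-methoxy-4-(triisopropylsilyloxy)phenyl]methyl N,N-di(propan-2-yl)carbamate; 7 (E)-2-(but-2-en-2-yl)-4,4,5,5-tetramethyl-1,3,2-dioxaborolane; 8 3,4-dimethoxybenzaldehyde (veratraldehyde)
Product: 13 (1R,2S,3E)-1-(3,4-dimethoxyphenyl)-4-[3-methoxy-4-(triisopropylsilyloxy)phenyl]-2,3-dimethylbut-3-en-1-ol, via lithiated carbamate 9 (not isolated), via boronate complex 10 (not isolated), via allylboronate 11 (not isolated), via borate ester 12 (not isolated)
Conditions: s-BuLi (1.2 equiv), chiral bis(oxazoline) ligand (1.3 equiv; e.g. 2,2-bis[(4S)-4-isopropyl-4,5-dihydrooxazol-2-yl]propane or its antipode, whichever gives (R)-9), toluene/Et2O, −78 °C, 3 h; 7 (1.3 equiv), −78 °C, 1 h, then → rt, 2 h; 8 (1.5 equiv), rt, 24 h; H2O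
Reagents that add atoms: none
Why: Deprotonation of 4 gives the configurationally labile α-carbamoyloxy benzyllithium 9, whose diastereomeric bis(oxazoline) complexes equilibrate at −78 °C (dynamic thermodynamic resolution) before boronic ester 7 traps the (R) complex with retention as boronate complex 10; on warming, the butenyl group migrates from boron to C7' anti to the departing carbamate (1,2-metalate rearrangement with inversion), which forms the C7'–C8' bond and gives the α-aryl (Z)-crotyl-type boronate 11, and 11 then adds to aldehyde 8 through a closed six-membered chair transition state to form C8–C7 and borate 12. The closest known reaction type is the lithiation–borylation–allylboration sequence of Hoppe-type lithiated carbamates with alkenyl pinacol boronates (Matteson-type 1,2-shift followed by carbonyl allylboration). No ring is closed. The C8 methyl, cis to C7' in 11 because boron is cis to it in 7, is forced axial in the chair, which gives the 7,8-syn relationship, while the aryl group of 8 is equatorial. The absolute configuration of C7 and C8 (7R,8S) is relayed from the boron-bearing C7' of (R)-11: the aldehyde bonds to the allyl face that carries boron while the guaiacyl group on C7' stays pseudo-equatorial to avoid a 1,3-diaxial clash with the axial C8 methyl, which also makes the new C7'=C8' bond E and erases the C7' stereocentre. The step needs high enantiomeric purity of 10 (chiral ligand and fast borylation at −78 °C), γ- over α-attack of the allyl unit (closed transition state) and benzylic over ortho lithiation (the carbamate-directed, α-oxygenated benzylic proton of 4 is by far the most acidic site).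

**Step 5**
Reactants: 13 (1R,2S,3E)-1-(3,4-dimethoxyphenyl)-4-[3-methoxy-4-(triisopropylsilyloxy)phenyl]-2,3-dimethylbut-3-en-1-ol
Product: 14 (1R,2S,3E)-1-(3,4-dimethoxyphenyl)-4-[3-methoxy-4-(triisopropylsilyloxy)phenyl]-2,3-dimethylbut-3-en-1-yl acetate
Conditions: Ac2O (2 equiv), DMAP (cat.), pyridine, 0 °C → rt
Reagents that add atoms: acetic anhydride, CC(=O)OC(C)=O
Why: DMAP-catalysed acetylation of a secondary alcohol under basic conditions that touch neither the styrene nor the silyl ether and do not ionise the electron-rich benzylic centre.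

**Step 6**
Reactants: 14 (1R,2S,3E)-1-(3,4-dimethoxyphenyl)-4-[3-methoxy-4-(triisopropylsilyloxy)phenyl]-2,3-dimethylbut-3-en-1-yl acetate
Product: 15 (1R,2S,3R)-1-(3,4-dimethoxyphenyl)-4-[3-methoxy-4-(triisopropylsilyloxy)phenyl]-2,3-dimethylbutyl acetate
Conditions: [Ir(cod)(L*)]BArF (2 mol %; L* = chiral phosphinite–oxazoline N,P ligand, enantiomer chosen to give 3R), H2 (50 bar), CH2Cl2, rt
Reagents that add atoms: none
Why: Iridium–N,P-ligand catalysed asymmetric hydrogenation of an unfunctionalised (E)-trisubstituted aryl alkene adds H2 syn to the alkene face chosen by the ligand and should set C8' as R (8,8'-syn); the hydroxyl is acetylated beforehand because a chelate model predicts that hydroxyl direction would deliver hydrogen to the opposite face, and the homogeneous catalyst is not expected to hydrogenolyse the benzylic acetate.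

**Step 7**
Reactants: 15 (1R,2S,3R)-1-(3,4-dimethoxyphenyl)-4-[3-methoxy-4-(triisopropylsilyloxy)phenyl]-2,3-dimethylbutyl acetate
Product: 16 (1R,2S,3R)-1-(3,4-dimethoxyphenyl)-4-(4-hydroxy-3-methoxyphenyl)-2,3-dimethylbutyl acetate (target)
Conditions: TBAF (1.1 equiv), AcOH (1.2 equiv), THF, 0 °C
Reagents that add atoms: none
Why: Fluoride-induced cleavage of an aryl silyl ether, buffered with acetic acid so that the phenoxide is protonated at once and the secondary acetate is neither hydrolysed nor transferred.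

**Compound list**
1 | 4-(hydroxymethyl)-2-methoxyphenol (vanillyl alcohol) | COc1cc(CO)ccc1O | starting material
2 | sodium 4-(hydroxymethyl)-2-methoxyphenolate | COc1cc(CO)ccc1[O-].[Na+] | intermediate
3 | [3-methoxy-4-(triisopropylsilyloxy)phenyl]methanol | COc1cc(CO)ccc1O[Si](C(C)C)(C(C)C)C(C)C | intermediate
4 | [3-methoxy-4-(triisopropylsilyloxy)phenyl]methyl N,N-di(propan-2-yl)carbamate | COc1cc(COC(=O)N(C(C)C)C(C)C)ccc1O[Si](C(C)C)(C(C)C)C(C)C | intermediate
5 | (Z)-2-bromobut-2-ene | C/C=C(/C)Br | starting material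
6 | (E)-but-2-en-2-yllithium | C/C=C(/C)[Li] | intermediate
7 | (E)-2-(but-2-en-2-yl)-4,4,5,5-tetramethyl-1,3,2-dioxaborolane | C/C=C(/C)B1OC(C)(C)C(C)(C)O1 | intermediate
8 | 3,4-dimethoxybenzaldehyde (veratraldehyde) | COc1ccc(C=O)cc1OC | starting material
9 | (R)-{[di(propan-2-yl)carbamoyl]oxy}[3-methoxy-4-(triisopropylsilyloxy)phenyl]methyllithium | [Li][C@@H](OC(=O)N(C(C)C)C(C)C)c1ccc(O[Si](C(C)C)(C(C)C)C(C)C)c(OC)c1 | intermediate
10 | lithium [(E)-but-2-en-2-yl][(R)-{[di(propan-2-yl)carbamoyl]oxy}[3-methoxy-4-(triisopropylsilyloxy)phenyl]methyl](pinacolato)borate | C/C=C(/C)[B-]1(OC(C)(C)C(C)(C)O1)[C@@H](OC(=O)N(C(C)C)C(C)C)c1ccc(O[Si](C(C)C)(C(C)C)C(C)C)c(OC)c1.[Li+] | intermediate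
11 | 2-[(1R,2Z)-1-[3-methoxy-4-(triisopropylsilyloxy)phenyl]-2-methylbut-2-en-1-yl]-4,4,5,5-tetramethyl-1,3,2-dioxaborolane | C/C=C(/C)[C@@H](B1OC(C)(C)C(C)(C)O1)c1ccc(O[Si](C(C)C)(C(C)C)C(C)C)c(OC)c1 | intermediate
12 | 2-{[(1R,2S,3E)-1-(3,4-dimethoxyphenyl)-4-[3-methoxy-4-(triisopropylsilyloxy)phenyl]-2,3-dimethylbut-3-en-1-yl]oxy}-4,4,5,5-tetramethyl-1,3,2-dioxaborolane | COc1cc(/C=C(\C)[C@H](C)[C@@H](OB3OC(C)(C)C(C)(C)O3)c2ccc(OC)c(OC)c2)ccc1O[Si](C(C)C)(C(C)C)C(C)C | intermediate
13 | (1R,2S,3E)-1-(3,4-dimethoxyphenyl)-4-[3-methoxy-4-(triisopropylsilyloxy)phenyl]-2,3-dimethylbut-3-en-1-ol | COc1cc(/C=C(\C)[C@H](C)[C@@H](O)c2ccc(OC)c(OC)c2)ccc1O[Si](C(C)C)(C(C)C)C(C)C | intermediate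
14 | (1R,2S,3E)-1-(3,4-dimethoxyphenyl)-4-[3-methoxy-4-(triisopropylsilyloxy)phenyl]-2,3-dimethylbut-3-en-1-yl acetate | COc1cc(/C=C(\C)[C@H](C)[C@@H](OC(C)=O)c2ccc(OC)c(OC)c2)ccc1O[Si](C(C)C)(C(C)C)C(C)C | intermediate
15 | (1R,2S,3R)-1-(3,4-dimethoxyphenyl)-4-[3-methoxy-4-(triisopropylsilyloxy)phenyl]-2,3-dimethylbutyl acetate | COc1cc(C[C@@H](C)[C@H](C)[C@@H](OC(C)=O)c2ccc(OC)c(OC)c2)ccc1O[Si](C(C)C)(C(C)C)C(C)C | intermediate
16 | (1R,2S,3R)-1-(3,4-dimethoxyphenyl)-4-(4-hydroxy-3-methoxyphenyl)-2,3-dimethylbutyl acetate | COc1cc(C[C@@H](C)[C@H](C)[C@@H](OC(C)=O)c2ccc(OC)c(OC)c2)ccc1O | target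

**Step count**
Total: 7 steps. Longest linear sequence: 6 steps (1, 2, 4, 5, 6, 7); step 3 is a one-step side branch.

**Steps most likely to fail**

Step 4. The lithiated benzylic carbamate may epimerise faster than it is borylated, or the boronate complex may form reversibly and migrate slowly, so that enantiomeric purity is lost before the allylboration relays it. The fallback creates the boron-bearing C7' stereocentre by catalysis instead of from a chiral carbenoid; it sets out from 3 and comes back to the route at 11. Oxidation of 3 with MnO2 gives 3-methoxy-4-(triisopropylsilyloxy)benzaldehyde F1. Condensation with tosylhydrazide gives N'-[(E)-[3-methoxy-4-(triisopropylsilyloxy)phenyl]methylidene]-4-methylbenzenesulfonohydrazide F2. Base-mediated formation of the diazo compound and its insertion into B2pin2 (NaH, toluene, 90 °C) gives the geminal bis(boronate) 2,2'-{[3-methoxy-4-(triisopropylsilyloxy)phenyl]methylene}bis(4,4,5,5-tetramethyl-1,3,2-dioxaborolane) F3. An enantiotopic-group-selective Suzuki–Miyaura coupling of F3 with 5 (Pd(OAc)2, chiral phosphoramidite, KOH, dioxane/H2O) forms the C7'–C8' bond with retention of the alkene geometry of 5 and should give 11, to which 8 is added as in step 4.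

Step 6. Facial selectivity may be insufficient if the substrate bias opposes the catalyst, and the acidic iridium hydrides may ionise the electron-rich benzylic acetate. The fallback lets the C7 hydroxyl direct the reduction of the regioisomeric 1,1-disubstituted alkene, which is assembled by aldol and Grignard chemistry; it sets out from 8 (with 3 as the source of the benzyl unit) and comes back at 15. Evans syn-aldol reaction of 8 with (R)-4-benzyl-3-propanoyl-1,3-oxazolidin-2-one (Bu2BOTf, i-Pr2NEt) gives (4R)-4-benzyl-3-[(2R,3R)-3-(3,4-dimethoxyphenyl)-3-hydroxy-2-methylpropanoyl]-1,3-oxazolidin-2-one F4. Me3Al/MeONHMe·HCl gives the Weinreb amide (2R,3R)-3-(3,4-dimethoxyphenyl)-3-hydroxy-N-methoxy-N,2-dimethylpropanamide F5. Alcohol 3 is converted with SOCl2 into [4-(chloromethyl)-2-methoxyphenoxy]tri(propan-2-yl)silane F6, whose Grignard reagent (excess) acylates with F5 to (3R,4R)-4-(3,4-dimethoxyphenyl)-4-hydroxy-1-[3-methoxy-4-(triisopropylsilyloxy)phenyl]-3-methylbutan-2-one F7. Takai–Lombardo methylenation (Zn, CH2Br2, TiCl4) gives (1R,2S)-1-(3,4-dimethoxyphenyl)-3-{[3-methoxy-4-(triisopropylsilyloxy)phenyl]methyl}-2-methylbut-3-en-1-ol F8. Hydroxyl-directed hydrogenation ([Rh(nbd)(dppb)]BF4, H2, CH2Cl2) should deliver hydrogen to the alkene face held next to rhodium in the chelate in which the C8 methyl avoids 1,2-allylic strain with the benzylic CH2, giving (1R,2S,3R)-1-(3,4-dimethoxyphenyl)-4-[3-methoxy-4-(triisopropylsilyloxy)phenyl]-2,3-dimethylbutan-1-ol F9. Acetylation as in step 5 gives 15.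

Step 7. Fluoride or the liberated phenoxide may cleave the secondary acetate or take over the acetyl group on the most advanced material. The fallback changes the protecting-group logic so that an aryl acetate is the last group removed; it sets out from 15 and comes back at 16. TBAF followed by K2CO3/MeOH removes both the silyl and the acetyl group to give (1R,2S,3R)-1-(3,4-dimethoxyphenyl)-4-(4-hydroxy-3-methoxyphenyl)-2,3-dimethylbutan-1-ol F10. Ac2O/pyridine gives (1R,2S,3R)-4-(4-acetoxy-3-methoxyphenyl)-1-(3,4-dimethoxyphenyl)-2,3-dimethylbutyl acetate F11. Chemoselective cleavage of the aryl acetate (NH4OAc, aqueous MeOH, rt) gives 16.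

**Further compounds**
F1 | step 4 | 3-methoxy-4-(triisopropylsilyloxy)benzaldehyde | COc1cc(C=O)ccc1O[Si](C(C)C)(C(C)C)C(C)C
F2 | step 4 | N'-[(E)-[3-methoxy-4-(triisopropylsilyloxy)phenyl]methylidene]-4-methylbenzenesulfonohydrazide | COc1cc(/C=N/NS(=O)(=O)c2ccc(C)cc2)ccc1O[Si](C(C)C)(C(C)C)C(C)C
F3 | step 4 | 2,2'-{[3-methoxy-4-(triisopropylsilyloxy)phenyl]methylene}bis(4,4,5,5-tetramethyl-1,3,2-dioxaborolane) | COc1cc(C(B2OC(C)(C)C(C)(C)O2)B2OC(C)(C)C(C)(C)O2)ccc1O[Si](C(C)C)(C(C)C)C(C)C
F4 | step 6 | (4R)-4-benzyl-3-[(2R,3R)-3-(3,4-dimethoxyphenyl)-3-hydroxy-2-methylpropanoyl]-1,3-oxazolidin-2-one | O=C1OC[C@@H](Cc2ccccc2)N1C(=O)[C@H](C)[C@@H](O)c1ccc(OC)c(OC)c1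
F5 | step 6 | (2R,3R)-3-(3,4-dimethoxyphenyl)-3-hydroxy-N-methoxy-N,2-dimethylpropanamide | CON(C)C(=O)[C@H](C)[C@@H](O)c1ccc(OC)c(OC)c1
F6 | step 6 | [4-(chloromethyl)-2-methoxyphenoxy]tri(propan-2-yl)silane | COc1cc(CCl)ccc1O[Si](C(C)C)(C(C)C)C(C)C
F7 | step 6 | (3R,4R)-4-(3,4-dimethoxyphenyl)-4-hydroxy-1-[3-methoxy-4-(triisopropylsilyloxy)phenyl]-3-methylbutan-2-one | COc1cc(CC(=O)[C@H](C)[C@@H](O)c2ccc(OC)c(OC)c2)ccc1O[Si](C(C)C)(C(C)C)C(C)C
F8 | step 6 | (1R,2S)-1-(3,4-dimethoxyphenyl)-3-{[3-methoxy-4-(triisopropylsilyloxy)phenyl]methyl}-2-methylbut-3-en-1-ol | COc1cc(CC(=C)[C@H](C)[C@@H](O)c2ccc(OC)c(OC)c2)ccc1O[Si](C(C)C)(C(C)C)C(C)C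
F9 | step 6 | (1R,2S,3R)-1-(3,4-dimethoxyphenyl)-4-[3-methoxy-4-(triisopropylsilyloxy)phenyl]-2,3-dimethylbutan-1-ol | COc1cc(C[C@@H](C)[C@H](C)[C@@H](O)c2ccc(OC)c(OC)c2)ccc1O[Si](C(C)C)(C(C)C)C(C)C
F10 | step 7 | (1R,2S,3R)-1-(3,4-dimethoxyphenyl)-4-(4-hydroxy-3-methoxyphenyl)-2,3-dimethylbutan-1-ol | COc1cc(C[C@@H](C)[C@H](C)[C@@H](O)c2ccc(OC)c(OC)c2)ccc1O
F11 | step 7 | (1R,2S,3R)-4-(4-acetoxy-3-methoxyphenyl)-1-(3,4-dimethoxyphenyl)-2,3-dimethylbutyl acetate | COc1cc(C[C@@H](C)[C@H](C)[C@@H](OC(C)=O)c2ccc(OC)c(OC)c2)ccc1OC(C)=O
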